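**Plan**

1. Retrosynthetic cuts, in order: the C7=C8 alkene (ring CH2-sulfone plus all-E crocetin dialdehyde, which already carries C8–C8' and the aldehyde); the ring bond C1–C6 (cation–olefin cyclisation); then C4–C5 and the C2–isopropenyl bond (two epoxide openings around a three-carbon glycidyl unit).
2. Feature that allows the ring step: the only ring is a cyclogeranyl-type cyclohexene (C1 quaternary with two methyls, C2 methylene, C3 carbinol, C4=C5 alkene with the C5 methyl, C6 methine bearing the chain). An open-chain tertiary C1 cation can therefore add to a C5=C6 alkene while the C3 oxygen, 1,3 to the C1 methyls, stays equatorial in the chair.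
3. Forward order: the acyclic chain is assembled first (isopropenyl + epichlorohydrin + Z-butenyl unit), the ring closes in step 8, the polyene is attached in step 12, and the silyl ether is removed last.
4. Stereochemistry: C3 (S) comes from (S)-epichlorohydrin, whose C–O bond is never broken. C6 (R) arises by 1,4-induction in the chair cyclisation (equatorial silyloxy, axial C7 imposed by the Z alkene, hence cis). The Z alkene comes from trans-hydroalumination/iodination of but-2-yn-1-ol; the chain E geometry comes with the dialdehyde, and C7=C8 (E) from the sulfone olefination.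

Key step: step 8

Remark: all-E crocetin dialdehyde is treated as a purchasable C20 building block; positions are quoted in carotenoid numbering (ring C1–C6, chain C7–C8').

**Route**

Step 1
Reactants: 1 but-2-yn-1-ol
Product: 3 (Z)-3-iodobut-2-en-1-ol, via cyclic alkenylalanate 2 (not isolated)
Conditions: NaAlH2(OCH2CH2OMe)2 (Red-Al), THF, 0 °C → rt; then I2, THF, −78 → 0 °C
Reagents that add atoms: iodine, II
Why: Hydroxyl-directed trans-hydroalumination of the propargylic alcohol places aluminium on C3 inside a five-membered alkoxyalanate ring, and iodinolysis of the C–Al bond with retention should give the iodoalkene with iodine cis to the CH2OH arm (Z).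

Step 2
Reactants: 3 (Z)-3-iodobut-2-en-1-ol
Product: 4 (Z)-1-(1-ethoxyethoxy)-3-iodobut-2-ene
Conditions: ethyl vinyl ether, PPTS (cat.), CH2Cl2, 0 °C → rt
Reagents that add atoms: ethyl vinyl ether, C=COCC
Why: Acid-catalysed addition of the alcohol to the enol ether (acetal protection) masks the hydroxyl for the lithiation, and a non-silyl group is chosen so that no oxygen-to-carbon silyl shift can occur in the cis-alkenyllithium.

Step 3
Reactants: 5 (S)-epichlorohydrin; 6 isopropenylmagnesium bromide
Product: 7 (S)-1-chloro-4-methylpent-4-en-2-ol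
Conditions: CuI (10 mol%), THF, −40 → −20 °C; aq NH4Cl
Reagents that add atoms: none
Why: Copper-catalysed Grignard opening of the epoxide at its unsubstituted carbon (SN2) leaves the C–O stereocentre and the chloride untouched, so the configuration of 5 is carried over.

Step 4
Reactants: 7 (S)-1-chloro-4-methylpent-4-en-2-ol
Product: 8 (S)-2-(2-methylprop-2-en-1-yl)oxirane
Conditions: powdered NaOH, Et2O, rt; distillation
Reagents that add atoms: none
Why: Intramolecular Williamson etherification, in which the alkoxide displaces chloride at the primary carbon, re-forms the epoxide on the other side of the stereocentre without touching it.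

Step 5
Reactants: 4 (Z)-1-(1-ethoxyethoxy)-3-iodobut-2-ene; 8 (S)-2-(2-methylprop-2-en-1-yl)oxirane
Product: 12 (2Z,5S)-3,7-dimethylocta-2,7-diene-1,5-diol, via alkenyllithium 9 (not isolated), via alkenylmagnesium bromide 10 (not isolated), via ethoxyethyl ether 11 (not isolated)
Conditions: 4, t-BuLi (2.1 equiv), Et2O, −78 °C; MgBr2·OEt2, −78 → −30 °C; CuI (10 mol%), 8, THF, −30 → 0 °C; then 1 M aq HCl, 0 °C → rt
Reagents that add atoms: none
Why: Iodine–lithium exchange and transmetalation to magnesium proceed with retention of the Z geometry, the copper-catalysed Grignard opens the terminal epoxide at CH2 (same reaction type as step 3) to make the C4–C5 bond, and dilute acid hydrolyses the acetal in the same flask.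

Step 6
Reactants: 12 (2Z,5S)-3,7-dimethylocta-2,7-diene-1,5-diol
Product: 13 (2Z,5S)-5-hydroxy-3,7-dimethylocta-2,7-dien-1-yl acetate
Conditions: AcCl (1.05 equiv), 2,4,6-collidine, CH2Cl2, −78 °C
Reagents that add atoms: acetyl chloride, CC(Cl)=O
Why: Kinetically selective acylation at low temperature with a hindered pyridine base should acetylate the primary allylic hydroxyl much faster than the secondary one.

Step 7
Reactants: 13 (2Z,5S)-5-hydroxy-3,7-dimethylocta-2,7-dien-1-yl acetate
Product: 14 (2Z,5S)-3,7-dimethyl-5-[(triisopropylsilyl)oxy]octa-2,7-dien-1-yl acetate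
Conditions: i-Pr3SiOTf, 2,6-lutidine, CH2Cl2, −78 → 0 °C
Reagents that add atoms: triisopropylsilyl triflate, CC(C)[Si](OS(=O)(=O)C(F)(F)F)(C(C)C)C(C)C
Why: Silyl triflate silylation of the secondary alcohol installs a bulky, aryl-free, acid-resistant ether that cannot act as a neighbouring group and should hold the equatorial position in step 8.

Step 8
Reactants: 14 (2Z,5S)-3,7-dimethyl-5-[(triisopropylsilyl)oxy]octa-2,7-dien-1-yl acetate
Product: 15 [(1R,4S)-2,6,6-trimethyl-4-[(triisopropylsilyl)oxy]cyclohex-2-en-1-yl]methyl acetate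
Conditions: HNTf2 (0.3 equiv), CH2Cl2, −78 °C; Et3N quench at −78 °C
Reagents that add atoms: none
Why: The superacid protonates the 1,1-disubstituted alkene to the tertiary C1 cation (kept apart from the silyl ether by the C2 methylene), C6 of the Z-trisubstituted alkene adds to it to make the C1–C6 bond, and the tertiary C5 cation then loses the axial C4 proton, giving the C4=C5 alkene and returning the proton. The closest known reaction is the Brønsted-acid cyclisation of geranyl and neryl acetates to α-cyclogeranyl acetates. The cyclohexene ring closes in a 6-endo-trig cation–olefin addition through a chair. The new C6 centre is set by the C3 centre: the silyloxy group stays equatorial to avoid a syn-diaxial clash with the axial C1 methyl, whereas the Z geometry forces the CH2OAc arm axial, and an equatorial and an axial group in a 1,4 relationship are cis, i.e. (1R,4S). Facial selectivity rests on this chair preference and on the geometric purity of 14; proton loss from C4 is favoured because the C6–H is equatorial and poorly aligned with the empty orbital while the axial C4–H lies syn to the acetoxymethyl carbonyl, and the low temperature, the non-nucleophilic counter-ion and the cold amine quench should keep the allylic acetate and the newly allylic silyl ether from ionising.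

Step 9
Reactants: 15 [(1R,4S)-2,6,6-trimethyl-4-[(triisopropylsilyl)oxy]cyclohex-2-en-1-yl]methyl acetate
Product: 16 [(1R,4S)-2,6,6-trimethyl-4-[(triisopropylsilyl)oxy]cyclohex-2-en-1-yl]methanol
Conditions: K2CO3, MeOH, 0 °C → rt
Reagents that add atoms: none
Why: Base-catalysed transesterification removes the primary acetate as methyl acetate while the silyl ether and both stereocentres (no acidic C–H) are unaffected.

Step 10
Reactants: 16 [(1R,4S)-2,6,6-trimethyl-4-[(triisopropylsilyl)oxy]cyclohex-2-en-1-yl]methanol
Product: 17 1-phenyl-5-({[(1R,4S)-2,6,6-trimethyl-4-[(triisopropylsilyl)oxy]cyclohex-2-en-1-yl]methyl}sulfanyl)-1H-tetrazole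
Conditions: 1-phenyl-1H-tetrazole-5-thiol, PPh3, DIAD, THF, 0 °C → rt
Reagents that add atoms: 1-phenyl-1H-tetrazole-5-thiol, SC1=NN=NN1c1ccccc1
Why: Mitsunobu thioetherification activates the primary hydroxyl as an alkoxyphosphonium ion that the acidic, highly nucleophilic thiol displaces at CH2, leaving the adjacent C6 centre untouched.

Step 11
Reactants: 17 1-phenyl-5-({[(1R,4S)-2,6,6-trimethyl-4-[(triisopropylsilyl)oxy]cyclohex-2-en-1-yl]methyl}sulfanyl)-1H-tetrazole
Product: 18 1-phenyl-5-({[(1R,4S)-2,6,6-trimethyl-4-[(triisopropylsilyl)oxy]cyclohex-2-en-1-yl]methyl}sulfonyl)-1H-tetrazole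
Conditions: (NH4)6Mo7O24·4H2O (10 mol%), 30% aq H2O2, EtOH, 0 °C → rt
Reagents that add atoms: hydrogen peroxide, OO
Why: Molybdate-catalysed peroxide oxidation of sulfide to sulfone is chemoselective for sulfur over the trisubstituted alkene, and because the sulfur is homoallylic rather than allylic no sigmatropic scrambling of the intermediate sulfoxide can occur.

Step 12
Reactants: 18 1-phenyl-5-({[(1R,4S)-2,6,6-trimethyl-4-[(triisopropylsilyl)oxy]cyclohex-2-en-1-yl]methyl}sulfonyl)-1H-tetrazole; 19 all-E crocetin dialdehyde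
Product: 21 (2E,4E,6E,8E,10E,12E,14E,16E)-2,6,11,15-tetramethyl-17-[(1R,4S)-2,6,6-trimethyl-4-[(triisopropylsilyl)oxy]cyclohex-2-en-1-yl]heptadeca-2,4,6,8,10,12,14,16-octaenal, via potassio sulfone 20 (not isolated)
Conditions: 18, KN(SiMe3)2 (1.05 equiv), THF, −78 °C; cannulated into 19 (3 equiv), THF, −78 °C → rt; aq NH4Cl
Reagents that add atoms: none
Why: In this Julia–Kocienski olefination the α-sulfonyl carbanion adds to one formyl group, Smiles transfer of the tetrazole to oxygen and loss of SO2 and tetrazololate form C7=C8, the potassium counter-ion and the conjugated aldehyde favour E, and the excess of dialdehyde with inverse addition should limit double olefination.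

Step 13
Reactants: 21 (2E,4E,6E,8E,10E,12E,14E,16E)-2,6,11,15-tetramethyl-17-[(1R,4S)-2,6,6-trimethyl-4-[(triisopropylsilyl)oxy]cyclohex-2-en-1-yl]heptadeca-2,4,6,8,10,12,14,16-octaenal
Product: 22 (2E,4E,6E,8E,10E,12E,14E,16E)-17-[(1R,4S)-4-hydroxy-2,6,6-trimethylcyclohex-2-en-1-yl]-2,6,11,15-tetramethylheptadeca-2,4,6,8,10,12,14,16-octaenal
Conditions: Bu4NF/AcOH (1:1, 5 equiv), THF, 0 °C → rt, argon, dark
Reagents that add atoms: none
Why: Fluoride cleaves the Si–O bond (silyl ether deprotection), and the acetic acid buffer should keep the medium near neutral so that the C6–H, vinylogous to the aldehyde through the polyene, is not removed and the allylic C3 alcohol does not ionise.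

**Compound list**

1 | but-2-yn-1-ol | CC#CCO | starting material
2 | sodium 2,2-bis(2-methoxyethoxy)-3-methyl-2,5-dihydro-1,2-oxaaluminol-2-uide (cyclic alkenylalanate) | CC1=CCO[Al-]1(OCCOC)OCCOC.[Na+] | intermediate
3 | (Z)-3-iodobut-2-en-1-ol | C/C(I)=C/CO | intermediate
4 | (Z)-1-(1-ethoxyethoxy)-3-iodobut-2-ene (acetal carbon: both epimers) | C/C(I)=C/COC(C)OCC | intermediate
5 | (S)-epichlorohydrin | ClC[C@@H]1CO1 | starting material
6 | isopropenylmagnesium bromide | C=C(C)[Mg]Br | starting material
7 | (S)-1-chloro-4-methylpent-4-en-2-ol | ClC[C@@H](O)CC(C)=C | intermediate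
8 | (S)-2-(2-methylprop-2-en-1-yl)oxirane | C=C(C)C[C@H]1CO1 | intermediate
9 | (E)-[4-(1-ethoxyethoxy)but-2-en-2-yl]lithium | [Li]/C(C)=C\COC(C)OCC | intermediate
10 | (Z)-[4-(1-ethoxyethoxy)but-2-en-2-yl]magnesium bromide | Br[Mg]/C(C)=C\COC(C)OCC | intermediate
11 | (4S,6Z)-8-(1-ethoxyethoxy)-2,6-dimethylocta-1,6-dien-4-ol (acetal carbon: both epimers) | C=C(C)C[C@H](O)C/C(C)=C\COC(C)OCC | intermediate
12 | (2Z,5S)-3,7-dimethylocta-2,7-diene-1,5-diol | C=C(C)C[C@H](O)C/C(C)=C\CO | intermediate
13 | (2Z,5S)-5-hydroxy-3,7-dimethylocta-2,7-dien-1-yl acetate | C=C(C)C[C@H](O)C/C(C)=C\COC(C)=O | intermediate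
14 | (2Z,5S)-3,7-dimethyl-5-[(triisopropylsilyl)oxy]octa-2,7-dien-1-yl acetate | C=C(C)C[C@H](O[Si](C(C)C)(C(C)C)C(C)C)C/C(C)=C\COC(C)=O | intermediate
15 | [(1R,4S)-2,6,6-trimethyl-4-[(triisopropylsilyl)oxy]cyclohex-2-en-1-yl]methyl acetate | CC1=C[C@@H](O[Si](C(C)C)(C(C)C)C(C)C)CC(C)(C)[C@H]1COC(C)=O | intermediate
16 | [(1R,4S)-2,6,6-trimethyl-4-[(triisopropylsilyl)oxy]cyclohex-2-en-1-yl]methanol | CC1=C[C@@H](O[Si](C(C)C)(C(C)C)C(C)C)CC(C)(C)[C@H]1CO | intermediate
17 | 1-phenyl-5-({[(1R,4S)-2,6,6-trimethyl-4-[(triisopropylsilyl)oxy]cyclohex-2-en-1-yl]methyl}sulfanyl)-1H-tetrazole | CC1=C[C@@H](O[Si](C(C)C)(C(C)C)C(C)C)CC(C)(C)[C@H]1CSC1=NN=NN1c1ccccc1 | intermediate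
18 | 1-phenyl-5-({[(1R,4S)-2,6,6-trimethyl-4-[(triisopropylsilyl)oxy]cyclohex-2-en-1-yl]methyl}sulfonyl)-1H-tetrazole | CC1=C[C@@H](O[Si](C(C)C)(C(C)C)C(C)C)CC(C)(C)[C@H]1CS(=O)(=O)C1=NN=NN1c1ccccc1 | intermediate
19 | crocetin dialdehyde, (2E,4E,6E,8E,10E,12E,14E)-2,6,11,15-tetramethylhexadeca-2,4,6,8,10,12,14-heptaenedial | O=C/C(C)=C/C=C/C(C)=C/C=C/C=C(C)/C=C/C=C(\C)C=O | starting material
20 | potassium salt of the α-sulfonyl carbanion of 18 | CC1=C[C@@H](O[Si](C(C)C)(C(C)C)C(C)C)CC(C)(C)[C@H]1[CH-]S(=O)(=O)C1=NN=NN1c1ccccc1.[K+] | intermediate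
21 | (2E,4E,6E,8E,10E,12E,14E,16E)-2,6,11,15-tetramethyl-17-[(1R,4S)-2,6,6-trimethyl-4-[(triisopropylsilyl)oxy]cyclohex-2-en-1-yl]heptadeca-2,4,6,8,10,12,14,16-octaenal | CC1=C[C@@H](O[Si](C(C)C)(C(C)C)C(C)C)CC(C)(C)[C@H]1/C=C/C(C)=C/C=C/C(C)=C/C=C/C=C(C)/C=C/C=C(\C)C=O | intermediate
22 | (2E,4E,6E,8E,10E,12E,14E,16E)-17-[(1R,4S)-4-hydroxy-2,6,6-trimethylcyclohex-2-en-1-yl]-2,6,11,15-tetramethylheptadeca-2,4,6,8,10,12,14,16-octaenal, i.e. (3S,6R)-3-hydroxy-8'-apo-ε-caroten-8'-al | CC1=C[C@@H](O)CC(C)(C)[C@H]1/C=C/C(C)=C/C=C/C(C)=C/C=C/C=C(C)/C=C/C=C(\C)C=O | target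

**Totals**

Total step count: 13.
Longest linear sequence: 11 steps (steps 1, 2, 5–13 from but-2-yn-1-ol); steps 3 and 4 form a two-step branch.

**Steps most likely to fail**

1. Step 8. What may go wrong: ring closure through the chair with an axial silyloxy group (or through a boat) would erode facial selectivity. Proton loss towards the C5 methyl or C6 would give alkene isomers. Acid-induced loss of the silyl group or ionisation of the allylic acetate could also compete. The fallback sets out from 14 and comes back at 15, making the same C1–C6 bond with a metal electrophile in place of the proton. Hg(OTf)2·PhNMe2 (divalent mercury) in MeNO2 at −20 °C should add to the terminal CH2 in the Markovnikov sense, the tertiary C1 cation should cyclise as before, and the amine should take up the C4 proton. This would give the organomercury triflate F1, in which one C1 methyl is CH2HgOTf. Washing with brine would exchange the anion to give the chloromercurial F2. Reduction with n-Bu3SnH and AIBN in toluene at 60 °C would replace mercury by hydrogen and deliver 15. The extra stereocentre at the mercurated carbon disappears in this reduction.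

2. Step 12. What may go wrong: slow addition of the hindered α-sulfonyl carbanion, its self-condensation, double olefination of the dialdehyde, or loss of E selectivity at C7=C8. The fallback sets out from 16 and comes back at 21, using a more nucleophilic phosphorus ylide. I2, PPh3 and imidazole in toluene would convert 16 into the primary iodide F3. Heating F3 with PPh3 in MeCN at 90 °C in a sealed tube would give the triphenylphosphonium iodide F4. NaN(SiMe3)2 in THF at −78 °C would give the ylide F5, which would be added to an excess of 19 (Wittig olefination). The product should be 21 together with its 7Z isomer F6. A trace of I2 in CH2Cl2 under diffuse light should equilibrate the mixture to the all-E compound 21.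

3. Step 13. What may go wrong: slow fluoride attack at the hindered silicon, so that prolonged exposure leads to double-bond migration through deprotonation at C6, E/Z isomerisation of the polyenal, or allylic ionisation at C3. The fallback sets out from 18 and comes back at 22, exchanging the protecting group before the polyene is present. HF·pyridine in THF/pyridine would remove the silyl group from the robust sulfone to give the hydroxy sulfone F7. Et3SiCl and imidazole in CH2Cl2 would give the triethylsilyl ether F8. KN(SiMe3)2 in THF at −78 °C would give its potassio derivative F9, and Julia–Kocienski olefination with an excess of 19 would give the triethylsilyl-protected polyenal F10. PPTS in MeOH/THF at 0 °C would then release 22 under very mild conditions.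

**Further compounds**

F1 | step 8 | [2,6-dimethyl-6-{[(trifluoromethanesulfonyloxy)mercurio]methyl}-4-[(triisopropylsilyl)oxy]cyclohex-2-en-1-yl]methyl acetate, oxygen-bearing and acetoxymethyl-bearing ring carbons configured as in 15, mercurated carbon as a mixture of epimers | CC1=C[C@@H](O[Si](C(C)C)(C(C)C)C(C)C)CC(C)(C[Hg]OS(=O)(=O)C(F)(F)F)[C@H]1COC(C)=O
F2 | step 8 | [6-[(chloromercurio)methyl]-2,6-dimethyl-4-[(triisopropylsilyl)oxy]cyclohex-2-en-1-yl]methyl acetate, ring configured as in F1 | CC1=C[C@@H](O[Si](C(C)C)(C(C)C)C(C)C)CC(C)(C[Hg]Cl)[C@H]1COC(C)=O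
F3 | step 12 | the primary iodide of 16, {[6-(iodomethyl)-1,5,5-trimethylcyclohex-1-en-3-yl]oxy}triisopropylsilane with the ring configured as in 16 | CC1=C[C@@H](O[Si](C(C)C)(C(C)C)C(C)C)CC(C)(C)[C@H]1CI
F4 | step 12 | triphenyl({2,6,6-trimethyl-4-[(triisopropylsilyl)oxy]cyclohex-2-en-1-yl}methyl)phosphonium iodide, ring configured as in 16 | CC1=C[C@@H](O[Si](C(C)C)(C(C)C)C(C)C)CC(C)(C)[C@H]1C[P+](c1ccccc1)(c1ccccc1)c1ccccc1.[I-]
F5 | step 12 | triphenyl({2,6,6-trimethyl-4-[(triisopropylsilyl)oxy]cyclohex-2-en-1-yl}methylidene)phosphorane, ring configured as in 16 | CC1=C[C@@H](O[Si](C(C)C)(C(C)C)C(C)C)CC(C)(C)[C@H]1C=P(c1ccccc1)(c1ccccc1)c1ccccc1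
F6 | step 12 | the 7Z isomer of 21 (16Z in the heptadecaoctaenal numbering) | CC1=C[C@@H](O[Si](C(C)C)(C(C)C)C(C)C)CC(C)(C)[C@H]1\C=C/C(C)=C/C=C/C(C)=C/C=C/C=C(C)/C=C/C=C(\C)C=O
F7 | step 13 | (1S,4R)-3,5,5-trimethyl-4-{[(1-phenyl-1H-tetrazol-5-yl)sulfonyl]methyl}cyclohex-2-en-1-ol | CC1=C[C@@H](O)CC(C)(C)[C@H]1CS(=O)(=O)C1=NN=NN1c1ccccc1
F8 | step 13 | the triethylsilyl ether of F7 | CC1=C[C@@H](O[Si](CC)(CC)CC)CC(C)(C)[C@H]1CS(=O)(=O)C1=NN=NN1c1ccccc1
F9 | step 13 | potassium salt of the α-sulfonyl carbanion of F8 | CC1=C[C@@H](O[Si](CC)(CC)CC)CC(C)(C)[C@H]1[CH-]S(=O)(=O)C1=NN=NN1c1ccccc1.[K+]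
F10 | step 13 | the triethylsilyl ether of 22 | CC1=C[C@@H](O[Si](CC)(CC)CC)CC(C)(C)[C@H]1/C=C/C(C)=C/C=C/C(C)=C/C=C/C=C(C)/C=C/C=C(\C)C=O
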